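Atom numbers C1–C15 follow eremophilane numbering. Ring A is C1–C5 plus C10, and ring B is C5–C10. C14 is the methyl on C5, C15 the methyl on C4, and C11–C13 the isopropenyl group on C7. β is the face that carries C14.

## Analysis of the target

- **Skeleton and configuration.** Target 22 is a cis-fused decalin of the eremophilane type, with the configuration 3R,4R,5R,7R,9R,10S. It carries a ketone at C8, an angelate at O-3, a senecioate at O-9 and an isopropenyl group at C7.
- **Relation of the stereocentres.** C14 on the quaternary C5 and H-10 are both β, which makes the fusion cis. C15, C11 and O-9 lie on the same β (convex) face, and O-3 is α.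
- **Conformation.** In the chair–chair conformer with C14 axial on ring A and equatorial on ring B, all four substituents at C3, C4, C7 and C9 are equatorial. The ring-flipped conformer has an all-equatorial diastereomer of its own (3β,4α,7α,9α). Equilibration can therefore finish the stereochemistry but cannot start it: one of these centres must first be tied kinetically to C5/C10.
- **Sensitive groups.**
  - The β,γ-unsaturated ketone: C7–H is doubly activated, and the conjugated 7(11)-enone is the thermodynamic sink.
  - The C8/C9 α-acyloxy ketone.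
  - The (Z)-angelate, which isomerises easily to the tiglate.
- **Hard points.**
  - The vicinal pair C4/C5.
  - Telling apart the two α-positions of C8.
  - The equatorial 3α-oxygen. It sits next to the equatorial C15 and 1,3-trans to the axial C14, a setting in which hydride reagents give the axial alcohol.
- **Feature that invites the key move.** C3 and C8 are both oxygenated and are joined through C2–C1–C10–C9. Read as a C3 ketone plus a C8=C9 enol ether, this is the δ,ε-unsaturated ketone retron of an oxy-Cope rearrangement. Reconnecting C3–C8 and cutting C1–C10 folds both rings into a bicyclo[2.2.2]octene. Its six-membered ring C3–C4–C5–C10–C9–C8 is a dearomatised phenol.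

## Retrosynthetic reasoning

**22 ⇒ 20 + 21.** The acyl–oxygen bond at O-9 is cut last. The α-acyloxy ketone and the isopropenyl ketone then meet only a mild acylation. The forward step must not move C7 or C9.

**20 ⇒ 18 (through 19).** The C9–O bond is cut and the C8 carbonyl is masked as the methyl enol ether C8(OMe)=C9. This solves the C7-versus-C9 problem, because the double bond marks C9. It also keeps ring B inert while ring A is finished. The forward oxidation must occur on the convex β face and must spare the isopropenyl and angelate double bonds.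

**18 ⇒ 15 + 16.** The acyl–oxygen bond at O-3 is cut. The esterification must keep the Z geometry of 16 and must stay non-acidic for the enol ether.

**15 ⇒ 12 (through 13 and 14).** The C4–H and C3–H bonds are removed, leading back to the exocyclic enone C15=C4–C3=O. A dissolving-metal reduction can then set C4 and C3 under thermodynamic control. This is possible only because C8 is masked, and because the 7β-isopropenyl group already locks the decalin in the right conformer.

**12 ⇒ 9 (through 10 and 11), the key disconnection.** C1–C10 is cut and C3–C8 is reconnected. The cis-decalin becomes a 2-vinylbicyclo[2.2.2]oct-5-en-2-ol.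
- No decalin stereocontrol is needed before this point, because C10 follows from the cage geometry.
- C3 and C8 leave the step in different masked forms.
- The forward [3,3] shift must close ring A, release ring B and give only the cis fusion.

**9 ⇒ 7 + 8.** The C2–C3 bond is cut. The addition must be 1,2 and must come from the face of the etheno bridge.

**7 ⇒ 6 ⇒ 5.** The two exocyclic double bonds C4=C15 and C11=C12 are traced back to two carbonyl groups, so both missing carbons arrive in one operation. The C3 ketone stays protected as its ketal during that operation.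

**5 ⇒ 3 + 4.** The bonds C5–C6 and C7–C8 are cut (Diels–Alder). This single cycloaddition makes the quaternary C5, the oxygenated bridgehead C8 and, through the endo rule, the 7β centre. That 7β centre is the kinetic anchor of the whole stereochemical scheme.

**3 ⇒ 2 ⇒ 1.** The dienone 3 is the dearomatised form of phenol 2. In 2 the ring oxygens already sit on C3, C4 and C8 and the methyl on C5. Phenol 2 comes from the commercial aldehyde 1 by deoxygenation of the formyl group.

## Alternatives that were turned down

**Alternative 1:** (the textbook route) Ring B is cut at C5–C6 and C9=C10, that is, a Robinson annulation of a 2,3-dimethyl-4-oxygenated cyclohexanone. It gives the octalone (4aR,5R,6R)-6-(tert-butyldimethylsilyloxy)-4a,5-dimethyl-4,4a,5,6,7,8-hexahydronaphthalen-2(3H)-one A1. It was turned down for four reasons.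
- In the 9(10)-en-8-one, C14 is axial on ring B, so the stable equatorial place at C7 is α, the wrong one.
- The cis fusion, O-9 and the isopropenyl group each need separate operations on a ketone whose two α-sides must be told apart.
- C7 would have to be inverted through the dienolate, which also leaks to the conjugated enone.
- The chiral ring A ketone costs several steps by itself.

**Alternative 2:** Ring A is cut at C4–C5 and C1–C10. The forward step is an endo Diels–Alder reaction of the quinone 2-methoxy-5-methylcyclohexa-2,5-diene-1,4-dione A2 with the diene (Z)-3-(tert-butyldimethylsilyloxy)penta-1,3-diene A3. It gives the cis-fused adduct A4. It was turned down for these reasons.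
- The endo rule places the outside methyl C15 cis to the quinone carbons, hence trans to C14.
- Hydride attack at C9 from the convex face gives 9α-OH. The adduct therefore belongs to the wrong all-equatorial family.
- Both C4 and C9 would have to be inverted, while C10 next to the C9 ketone can epimerise.
- The C6 carbonyl must be deleted and the isopropenyl group is still missing.

**Alternative 3:** The same oxy-Cope rearrangement, but with the cage taken from the chiral pool. The terpenoid enone (5,6-trans)-6-methoxy-2,3-dimethyl-5-(prop-1-en-2-yl)cyclohex-2-en-1-one A5 would be bridged between C8 and C5 with a two-carbon acetylene equivalent (double Michael addition, then elimination). This gives the bicyclooctenone A6. It was turned down for these reasons.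
- The new etheno bridge must form anti to the isopropenyl group, so that group points toward the carbonyl bridge and becomes 7α after the rearrangement.
- A 7α substituent drives the decalin into the other conformer, in which equilibration gives 4α and 3β.
- C7 would have to be corrected at the very end through the dienolate.
- A5 needs four steps from the commercial terpene.

Key step: step 7

Assumption: 1, 4, 8, 16 and 21 are taken as commercial. The names of 12–22 use the eremophilane numbering given at the top.

## Steps

Step 1
Reactants: 1 2-hydroxy-3,4-dimethoxybenzaldehyde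
Product: 2 2,3-dimethoxy-6-methylphenol
Conditions: H2 (3 bar), Pd/C, AcOH, rt
Reagents that add atoms: none
Why: Hydrogenolysis of an electron-rich ortho-hydroxybenzaldehyde; the formyl group is reduced to the benzylic alcohol, whose activated C–O bond is then cleaved. No stereocentre is involved.

Step 2
Reactants: 2 2,3-dimethoxy-6-methylphenol
Product: 3 5,6,6-trimethoxy-2-methylcyclohexa-2,4-dien-1-one
Conditions: PhI(OAc)2, MeOH, 0 °C
Reagents that add atoms: methanol CO
Why: Oxidative dearomatisation of a 2-methoxyphenol to a masked o-benzoquinone; methanol traps the phenoxenium ion at the methoxy-bearing ortho carbon, where the charge is best stabilised. The substituents on both diene termini should slow self-dimerisation.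

Step 3
Reactants: 3 5,6,6-trimethoxy-2-methylcyclohexa-2,4-dien-1-one; 4 but-3-en-2-one
Product: 5 (1S,4R,8S)-8-acetyl-3,3,4-trimethoxy-1-methylbicyclo[2.2.2]oct-5-en-2-one (acetyl syn to the C5=C6 etheno bridge)
Conditions: (R)-1-(2-methylphenyl)-3,3-diphenyltetrahydropyrrolo[1,2-c][1,3,2]oxazaborole·HNTf2 (cat.), CH2Cl2, −78 to −40 °C
Reagents that add atoms: none
Why: Proposed new method: the boron cation binds the carbonyl oxygen of 4 and lowers its LUMO; the push–pull diene 3 bonds with its nucleophilic methyl-bearing terminus to the CH2 of 4 and with its methoxy-stabilised terminus to the α-carbon (acetyl next to the bridgehead OMe), endo, on the Re face of C3 of 4, which the catalyst has to leave open (the mirror-image catalyst is equally available if the sense is opposite). The closest known types are the uncatalysed Diels–Alder reaction of 6,6-dialkoxycyclohexa-2,4-dienones with vinyl ketones and the oxazaborolidinium-catalysed enantioselective Diels–Alder reaction of vinyl ketones with cyclohexa-1,3-dienes. The step sets C5, C8 and C7.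

Step 4
Reactants: 5 (1S,4R,8S)-8-acetyl-3,3,4-trimethoxy-1-methylbicyclo[2.2.2]oct-5-en-2-one
Product: 6 (1S,4R,8R)-3,3,4-trimethoxy-1-methyl-2-methylidene-8-(prop-1-en-2-yl)bicyclo[2.2.2]oct-5-ene
Conditions: MePPh3Br, KOtBu (excess), THF, −78 °C to 65 °C
Reagents that add atoms: methyltriphenylphosphonium bromide C[P+](c1ccccc1)(c1ccccc1)c1ccccc1.[Br-]
Why: Double Wittig methylenation that brings in C12 and C15. The methyl ketone reacts in the cold before C7 can epimerise, and the non-enolisable ring ketone follows on warming. The ketal keeps C3 out of the reaction.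

Step 5
Reactants: 6 (1S,4R,8R)-3,3,4-trimethoxy-1-methyl-2-methylidene-8-(prop-1-en-2-yl)bicyclo[2.2.2]oct-5-ene
Product: 7 (1R,4S,7R)-1-methoxy-4-methyl-3-methylidene-7-(prop-1-en-2-yl)bicyclo[2.2.2]oct-5-en-2-one
Conditions: 1 M aq. HCl, THF, 0 °C
Reagents that add atoms: water O
Why: Acid hydrolysis of an allylic dimethyl ketal through an oxocarbenium ion conjugated with C4=C15. The bridgehead ether cannot ionise, and the mild acid should spare the isopropenyl group.

Step 6
Reactants: 7 (1R,4S,7R)-1-methoxy-4-methyl-3-methylidene-7-(prop-1-en-2-yl)bicyclo[2.2.2]oct-5-en-2-one; 8 vinylmagnesium bromide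
Product: 9 (1R,2S,4S,7R)-2-ethenyl-1-methoxy-4-methyl-3-methylidene-7-(prop-1-en-2-yl)bicyclo[2.2.2]oct-5-en-2-ol (vinyl syn to the etheno bridge)
Conditions: LaCl3·2LiCl (0.3 equiv), THF, −78 to 0 °C; aq. NH4Cl
Reagents that add atoms: none
Why: Lanthanide-promoted 1,2-addition of a Grignard reagent to an enone. The face next to the ethano bridge is shielded by the inward C7–H and C6–H bonds, so attack should come past the flat etheno bridge, as is usual for bicyclo[2.2.2]oct-5-en-2-ones. C4 is sp2 and exerts no opposing bias.

Step 7
Reactants: 9 (1R,2S,4S,7R)-2-ethenyl-1-methoxy-4-methyl-3-methylidene-7-(prop-1-en-2-yl)bicyclo[2.2.2]oct-5-en-2-ol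
Product: 12 (5S,7R,10R)-8-methoxyeremophila-4(15),8,11-trien-3-one, via potassium alkoxide 10 (not isolated), via potassium dienolate 11 (not isolated)
Conditions: KH, 18-crown-6, THF, 0 °C to rt; aq. NH4Cl, −78 °C
Reagents that add atoms: none
Why: KH gives alkoxide 10, whose oxyanion weakens C3–C8 and triggers an anionic oxy-Cope ([3,3]-sigmatropic) rearrangement over C1=C2–C3–C8–C9=C10, the established behaviour of 2-vinylbicyclo[2.2.2]oct-5-en-2-olates, including those with a bridgehead methoxy group. C3–C8 breaks and C1–C10 forms, so ring A is closed through the boat-like six-centre transition state that the cage enforces, while ring B is set free from the cage. C1 can reach C10 only on the face of the etheno bridge that looks at the carbinol bridge, so H-10 must end cis to C14 and only the cis-decalin can form. C5 and C7 pass through untouched, and because the isopropenyl group was syn to the etheno bridge it ends 7β, cis to C14. Only a vinyl group syn to the etheno bridge can rearrange, which step 6 secures. The exocyclic C4=C15 cannot compete because it would close a four-membered ring, and the neutral Cope shift of the isopropenyl/etheno diene lacks the oxyanion and is far slower. The two carbonyl groups emerge differentiated: C3 as the cross-conjugated dienolate 11 (protonated at C2 to give 12) and C8 as a methyl enol ether with its double bond fixed at C8=C9. Enolate formation and loss of cage strain make the step irreversible.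

Step 8
Reactants: 12 (5S,7R,10R)-8-methoxyeremophila-4(15),8,11-trien-3-one
Product: 15 (3R,4R,5S,7R,10R)-8-methoxyeremophila-8,11-dien-3-ol (3α-OH and 4β-CH3), via lithium enolate 13 (not isolated), via ketone 14 (not isolated)
Conditions: Li, NH3(l)/THF, −78 °C; then MeOH, −33 °C
Reagents that add atoms: none
Why: Dissolving-metal reduction of the enone to enolate 13, axial (α) protonation at C4 to give 14 with C15 equatorial (methoxide can also equilibrate this centre), then ketyl reduction to the equatorial 3α-alcohol. This is the outcome known for 3-ketones flanked by an equatorial 4-methyl and a syn-axial 5-methyl group, where hydrides give the axial epimer. The 7β-isopropenyl group holds the conformer in which 4β and 3α are equatorial, and the isolated alkenes and the enol ether are inert.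

Step 9
Reactants: 15 (3R,4R,5S,7R,10R)-8-methoxyeremophila-8,11-dien-3-ol; 16 (2Z)-2-methylbut-2-enoic acid (angelic acid)
Product: 18 (3R,4R,5S,7R,10R)-8-methoxyeremophila-8,11-dien-3-yl (2Z)-2-methylbut-2-enoate, via mixed anhydride 17 (not isolated)
Conditions: 2,4,6-trichlorobenzoyl chloride, Et3N, toluene, rt then 80 °C
Reagents that add atoms: none
Why: Yamaguchi esterification run without a nucleophilic pyridine catalyst, the usual way to make angelates without Z-to-E isomerisation. The medium stays basic, so the enol ether survives.

Step 10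
Reactants: 18 (3R,4R,5S,7R,10R)-8-methoxyeremophila-8,11-dien-3-yl (2Z)-2-methylbut-2-enoate
Product: 20 (3R,4R,5R,7R,9R,10S)-9-hydroxy-8-oxoeremophil-11-en-3-yl (2Z)-2-methylbut-2-enoate, via methoxy epoxide 19 (not isolated)
Conditions: dimethyldioxirane (1 equiv), acetone/CH2Cl2, −78 °C; then H2O, NaHCO3, 0 °C
Reagents that add atoms: dimethyldioxirane CC1(C)OO1; water O
Why: Rubottom-type oxidation of an enol ether. The electron-rich C8=C9 bond reacts far faster than the isopropenyl or angelate double bonds. The α face is blocked by C4, which is axial on ring B, so oxygen should enter from the convex β face. Hydrolysis of 19 unveils the C8 ketone under near-neutral conditions that leave the already stable 7β centre alone.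

Step 11
Reactants: 20 (3R,4R,5R,7R,9R,10S)-9-hydroxy-8-oxoeremophil-11-en-3-yl (2Z)-2-methylbut-2-enoate; 21 3-methylbut-2-enoyl chloride
Product: 22 (3R,4R,5R,7R,9R,10S)-9-[(3-methylbut-2-enoyl)oxy]-8-oxoeremophil-11-en-3-yl (2Z)-2-methylbut-2-enoate (target)
Conditions: pyridine, CH2Cl2, 0 °C
Reagents that add atoms: none
Why: Acylation of an equatorial α-hydroxy ketone with an acid chloride and a weak base. No stereocentre is touched, and pyridine is too weak to enolise C8 toward C7.

## Compound list

1 | 2-hydroxy-3,4-dimethoxybenzaldehyde | COc1ccc(C=O)c(O)c1OC | starting material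
2 | 2,3-dimethoxy-6-methylphenol | COc1ccc(C)c(O)c1OC | intermediate
3 | 5,6,6-trimethoxy-2-methylcyclohexa-2,4-dien-1-one | CC1=CC=C(OC)C(OC)(OC)C1=O | intermediate
4 | but-3-en-2-one | CC(=O)C=C | starting material
5 | (1S,4R,8S)-8-acetyl-3,3,4-trimethoxy-1-methylbicyclo[2.2.2]oct-5-en-2-one | CC(=O)[C@H]1C[C@@]2(C)C=C[C@]1(OC)C(OC)(OC)C2=O | intermediate
6 | (1S,4R,8R)-3,3,4-trimethoxy-1-methyl-2-methylidene-8-(prop-1-en-2-yl)bicyclo[2.2.2]oct-5-ene | C=C(C)[C@H]1C[C@@]2(C)C=C[C@]1(OC)C(OC)(OC)C2=C | intermediate
7 | (1R,4S,7R)-1-methoxy-4-methyl-3-methylidene-7-(prop-1-en-2-yl)bicyclo[2.2.2]oct-5-en-2-one | C=C(C)[C@H]1C[C@@]2(C)C=C[C@]1(OC)C(=O)C2=C | intermediate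
8 | vinylmagnesium bromide | C=C[Mg]Br | starting material
9 | (1R,2S,4S,7R)-2-ethenyl-1-methoxy-4-methyl-3-methylidene-7-(prop-1-en-2-yl)bicyclo[2.2.2]oct-5-en-2-ol | C=C(C)[C@H]1C[C@@]2(C)C=C[C@]1(OC)[C@](O)(C=C)C2=C | intermediate
10 | potassium alkoxide of 9 | C=C(C)[C@H]1C[C@@]2(C)C=C[C@]1(OC)[C@]([O-])(C=C)C2=C.[K+] | intermediate
11 | potassium 8-methoxyeremophila-2,4(15),8,11-tetraen-3-olate | C=C(C)[C@H]1C[C@@]2(C)[C@H](CC=C([O-])C2=C)C=C1OC.[K+] | intermediate
12 | (5S,7R,10R)-8-methoxyeremophila-4(15),8,11-trien-3-one | C=C(C)[C@H]1C[C@@]2(C)[C@H](CCC(=O)C2=C)C=C1OC | intermediate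
13 | lithium 8-methoxyeremophila-3,8,11-trien-3-olate | C=C(C)[C@H]1C[C@@]2(C)[C@H](CCC([O-])=C2C)C=C1OC.[Li+] | intermediate
14 | (4R,5S,7R,10R)-8-methoxyeremophila-8,11-dien-3-one | C=C(C)[C@H]1C[C@@]2(C)[C@H](CCC(=O)[C@@H]2C)C=C1OC | intermediate
15 | (3R,4R,5S,7R,10R)-8-methoxyeremophila-8,11-dien-3-ol | C=C(C)[C@H]1C[C@@]2(C)[C@H](CC[C@@H](O)[C@@H]2C)C=C1OC | intermediate
16 | (2Z)-2-methylbut-2-enoic acid | C/C=C(/C)C(=O)O | starting material
17 | (2Z)-2-methylbut-2-enoic 2,4,6-trichlorobenzoic anhydride | C/C=C(/C)C(=O)OC(=O)c1c(Cl)cc(Cl)cc1Cl | intermediate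
18 | (3R,4R,5S,7R,10R)-8-methoxyeremophila-8,11-dien-3-yl (2Z)-2-methylbut-2-enoate | C=C(C)[C@H]1C[C@@]2(C)[C@H](CC[C@@H](OC(=O)/C(C)=C\C)[C@@H]2C)C=C1OC | intermediate
19 | 8β,9β-epoxy-8α-methoxyeremophil-11-en-3α-yl (2Z)-2-methylbut-2-enoate | C=C(C)[C@H]1C[C@@]2(C)[C@H](CC[C@@H](OC(=O)/C(C)=C\C)[C@@H]2C)[C@H]3O[C@@]13OC | intermediate
20 | (3R,4R,5R,7R,9R,10S)-9-hydroxy-8-oxoeremophil-11-en-3-yl (2Z)-2-methylbut-2-enoate | C=C(C)[C@H]1C[C@@]2(C)[C@H](CC[C@@H](OC(=O)/C(C)=C\C)[C@@H]2C)[C@@H](O)C1=O | intermediate
21 | 3-methylbut-2-enoyl chloride | CC(C)=CC(=O)Cl | starting material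
22 | (3R,4R,5R,7R,9R,10S)-9-[(3-methylbut-2-enoyl)oxy]-8-oxoeremophil-11-en-3-yl (2Z)-2-methylbut-2-enoate | C=C(C)[C@H]1C[C@@]2(C)[C@H](CC[C@@H](OC(=O)/C(C)=C\C)[C@@H]2C)[C@@H](OC(=O)C=C(C)C)C1=O | target

## Step count and least certain steps

Total step count: 11. Longest linear sequence: 11 (1 to 22).

**Step 3 (proposed new method).**
- Risk: the vinylogous-ester carbonyl of 3 is more Lewis basic than that of 4 and may tie up the catalyst. An uncatalysed background reaction would then erode the enantioselectivity. The two opposing substituent effects on the diene could also let some of the reversed regiochemistry through.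
- Fallback (known chemistry): 3 and 4 are combined thermally without catalyst (toluene, 80 °C). This gives the racemate, that is, 5 together with its mirror image (1R,4S,8R)-8-acetyl-3,3,4-trimethoxy-1-methylbicyclo[2.2.2]oct-5-en-2-one F1. Preparative chromatography on a chiral stationary phase removes F1, and the route is rejoined at 5.

**Step 7 (key step).**
- Risk: the cross-conjugated dienolate and the exocyclic enone formed on quenching may add to each other. The strong base may move the skipped C8=C9/C11=C12 diene into conjugation through the doubly allylic C7–H. The hindered alkoxide may fragment instead of rearranging.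
- Fallback: the rearrangement is run on a substrate without the exocyclic double bond.
  - From 7, conjugate reduction with [(Ph3P)CuH]6 gives 1-methoxy-3,4-dimethyl-7-(prop-1-en-2-yl)bicyclo[2.2.2]oct-5-en-2-one (3-methyl anti to the etheno bridge) F2.
  - Addition of 8 gives the carbinol 2-ethenyl-1-methoxy-3,4-dimethyl-7-(prop-1-en-2-yl)bicyclo[2.2.2]oct-5-en-2-ol F3. The methyl group now also steers the vinyl group to the etheno face.
  - KH/18-crown-6 gives the 4α-methyl ketone 4-epi-8-methoxyeremophila-8,11-dien-3-one F4.
  - NaOMe in MeOH equilibrates C4, and the route is rejoined at 14, which is reduced as in step 8.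

**Step 2.**
- Risk: methanol may attack the free para position, which is also activated by the 3-methoxy group. Further oxidation to a p-quinone derivative would follow. Slow dimerisation of 3 during isolation is also possible.
- Fallback: the para position is blocked.
  - From 2, N-bromosuccinimide gives 4-bromo-2,3-dimethoxy-6-methylphenol F5.
  - PhI(OAc)2 in MeOH gives 4-bromo-5,6,6-trimethoxy-2-methylcyclohexa-2,4-dien-1-one F6.
  - Cycloaddition with 4 gives 8-acetyl-5-bromo-3,3,4-trimethoxy-1-methylbicyclo[2.2.2]oct-5-en-2-one F7.
  - Bu3SnH with Pd(PPh3)4 removes the vinylic bromine, and the route is rejoined at 5.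

**Step 6.**
- Risk: conjugate addition to the unhindered exocyclic CH2, or attack from the ethano face, which would give a carbinol that cannot rearrange.
- Fallback: a slimmer and harder nucleophile is used.
  - From 7, lithium (trimethylsilyl)acetylide gives the 2-[(trimethylsilyl)ethynyl] carbinol F8.
  - K2CO3 in MeOH gives the 2-ethynyl carbinol F9.
  - Semihydrogenation (H2, Pd/CaCO3 poisoned with Pb(OAc)2, quinoline) rejoins the route at 9.

**Step 8.**
- Risk: protonation of the enolate at C4 from the β face followed by fast reduction before equilibration. Amide-induced conjugation of the skipped diene with subsequent over-reduction is also possible.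
- Fallback: the three events are separated and the carbinol centre is set by a redox equilibrium.
  - From 12, [(Ph3P)CuH]6 and then NaOMe/MeOH give 14.
  - NaBH4 gives the axial alcohol (3S)-8-methoxyeremophila-8,11-dien-3-ol F10.
  - Al(OiPr)3 in iPrOH with a trace of acetone (Meerwein–Ponndorf–Verley/Oppenauer equilibration) converts it into the equatorial epimer, and the route is rejoined at 15.

**Step 10.**
- Risk: hydrolysis of the enol ether before oxidation, which would lose the regiochemical information. Attack on the α face and competing epoxidation of the isopropenyl group are also possible.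
- Fallback for the facial problem: the 9α-epimer 9α-hydroxy-8-oxoeremophil-11-en-3α-yl (2Z)-2-methylbut-2-enoate F11 carries an axial, ketone-activated hydroxyl group that is open to backside attack from the convex face. A Mitsunobu reaction with 3-methylbut-2-enoic acid (PPh3, diisopropyl azodicarboxylate) inverts C9 and installs the ester, and the route is rejoined at 22.

## Further compounds

F1 | step 3 | (1R,4S,8R)-8-acetyl-3,3,4-trimethoxy-1-methylbicyclo[2.2.2]oct-5-en-2-one | CC(=O)[C@@H]1C[C@]2(C)C=C[C@@]1(OC)C(OC)(OC)C2=O
F2 | step 7 | 1-methoxy-3,4-dimethyl-7-(prop-1-en-2-yl)bicyclo[2.2.2]oct-5-en-2-one (3-methyl anti to the etheno bridge) | C=C(C)[C@H]1C[C@@]2(C)C=C[C@]1(OC)C(=O)[C@H]2C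
F3 | step 7 | 2-ethenyl-1-methoxy-3,4-dimethyl-7-(prop-1-en-2-yl)bicyclo[2.2.2]oct-5-en-2-ol | C=C(C)[C@H]1C[C@@]2(C)C=C[C@]1(OC)[C@](O)(C=C)[C@H]2C
F4 | step 7 | 4-epi-8-methoxyeremophila-8,11-dien-3-one (4α-methyl) | C=C(C)[C@H]1C[C@@]2(C)[C@H](CCC(=O)[C@H]2C)C=C1OC
F5 | step 2 | 4-bromo-2,3-dimethoxy-6-methylphenol | COc1c(Br)cc(C)c(O)c1OC
F6 | step 2 | 4-bromo-5,6,6-trimethoxy-2-methylcyclohexa-2,4-dien-1-one | CC1=CC(Br)=C(OC)C(OC)(OC)C1=O
F7 | step 2 | 8-acetyl-5-bromo-3,3,4-trimethoxy-1-methylbicyclo[2.2.2]oct-5-en-2-one | CC(=O)[C@H]1C[C@@]2(C)C=C(Br)[C@]1(OC)C(OC)(OC)C2=O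
F8 | step 6 | 1-methoxy-4-methyl-3-methylidene-7-(prop-1-en-2-yl)-2-[(trimethylsilyl)ethynyl]bicyclo[2.2.2]oct-5-en-2-ol | C=C(C)[C@H]1C[C@@]2(C)C=C[C@]1(OC)[C@](O)(C#C[Si](C)(C)C)C2=C
F9 | step 6 | 2-ethynyl-1-methoxy-4-methyl-3-methylidene-7-(prop-1-en-2-yl)bicyclo[2.2.2]oct-5-en-2-ol | C=C(C)[C@H]1C[C@@]2(C)C=C[C@]1(OC)[C@](O)(C#C)C2=C
F10 | step 8 | (3S)-8-methoxyeremophila-8,11-dien-3-ol (3β-OH, axial) | C=C(C)[C@H]1C[C@@]2(C)[C@H](CC[C@H](O)[C@@H]2C)C=C1OC
F11 | step 10 | 9α-hydroxy-8-oxoeremophil-11-en-3α-yl (2Z)-2-methylbut-2-enoate | C=C(C)[C@H]1C[C@@]2(C)[C@H](CC[C@@H](OC(=O)/C(C)=C\C)[C@@H]2C)[C@H](O)C1=O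
A1 | alternative 1 | (4aR,5R,6R)-6-(tert-butyldimethylsilyloxy)-4a,5-dimethyl-4,4a,5,6,7,8-hexahydronaphthalen-2(3H)-one | O=C1C=C2CC[C@@H](O[Si](C)(C)C(C)(C)C)[C@H](C)[C@@]2(C)CC1
A2 | alternative 2 | 2-methoxy-5-methylcyclohexa-2,5-diene-1,4-dione | COC1=CC(=O)C(C)=CC1=O
A3 | alternative 2 | (Z)-3-(tert-butyldimethylsilyloxy)penta-1,3-diene | C/C=C(/C=C)O[Si](C)(C)C(C)(C)C
A4 | alternative 2 | cis-fused endo adduct of A2 and A3 (C15 trans to C14) | COC1=CC(=O)[C@]2(C)[C@H](C)C(O[Si](C)(C)C(C)(C)C)=CC[C@@H]2C1=O
A5 | alternative 3 | (5,6-trans)-6-methoxy-2,3-dimethyl-5-(prop-1-en-2-yl)cyclohex-2-en-1-one | C=C(C)[C@@H]1CC(C)=C(C)C(=O)[C@H]1OC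
A6 | alternative 3 | 1-methoxy-3,4-dimethyl-7-(prop-1-en-2-yl)bicyclo[2.2.2]oct-5-en-2-one (isopropenyl anti to the etheno bridge) | C=C(C)[C@@H]1C[C@@]2(C)C=C[C@]1(OC)C(=O)[C@@H]2C
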